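**Strategy.** With the phenol carbon as C1, the single benzene ring (ring A) carries Br on C2, C3 and C6, the hydroxymethyl carbon C7 on C4 and H on C5. The route cuts the C2–Br and C3–Br bonds back to a C2–C3 aryne. Since these adjacent ring carbons bear the same atom, one vicinal dibromination installs both, including the C3 bromine meta to oxygen that electrophilic bromination cannot place, and the direction of addition is irrelevant. The precursor is an ortho-silylaryl triflate (Me3Si on C3, triflate on C2) that already holds C6–Br, the C1 oxygen as a MOM ether and C7 as a dioxolane.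

Key step: step 7

Remark: the hydroxyl of 2 para to the formyl group is taken as the more acidic one; atom labels C1–C7 are those of the target; no compound in the route has a stereocentre.

**Step 1**
Reactants: 1 5-bromovanillin (3-bromo-4-hydroxy-5-methoxybenzaldehyde)
Product: 2 3-bromo-4,5-dihydroxybenzaldehyde
Conditions: BBr3, CH2Cl2, −78 °C → rt; then H2O
Reagents that add atoms: none
Why: Lewis-acid-mediated O-demethylation of an aryl methyl ether (boron coordinates oxygen, bromide attacks the methyl group) frees the second hydroxyl while the aldehyde and the aryl bromide are untouched.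

**Step 2**
Reactants: 2 3-bromo-4,5-dihydroxybenzaldehyde; 3 chloromethyl methyl ether
Product: 4 3-bromo-5-hydroxy-4-(methoxymethoxy)benzaldehyde
Conditions: K2CO3 (1.1 equiv), acetone, 0 °C → rt
Reagents that add atoms: chloromethyl methyl ether, COCCl
Why: Williamson-type O-alkylation under acidity control, in which one equivalent of weak base ionises mainly the hydroxyl para to the formyl group and ortho to bromine, as in the 4-O-selective alkylations of protocatechualdehydes.

**Step 3**
Reactants: 4 3-bromo-5-hydroxy-4-(methoxymethoxy)benzaldehyde; 5 isopropyl isocyanate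
Product: 6 3-bromo-5-formyl-2-(methoxymethoxy)phenyl N-isopropylcarbamate
Conditions: Et3N (cat.), CH2Cl2, rt
Reagents that add atoms: isopropyl isocyanate, CC(C)N=C=O
Why: Base-catalysed addition of the remaining phenol to the isocyanate (carbamoylation) installs a secondary carbamate that directs ortho-metalation and is later removed under mild base.

**Step 4**
Reactants: 6 3-bromo-5-formyl-2-(methoxymethoxy)phenyl N-isopropylcarbamate; 7 1,2-bis(trimethylsilyloxy)ethane
Product: 8 3-bromo-5-(1,3-dioxolan-2-yl)-2-(methoxymethoxy)phenyl N-isopropylcarbamate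
Conditions: TMSOTf (cat.), CH2Cl2, −78 °C; then pyridine
Reagents that add atoms: 1,2-bis(trimethylsilyloxy)ethane, C[Si](C)(C)OCCO[Si](C)(C)C
Why: Acetalisation under Noyori conditions (bis-silyl ether of the diol, catalytic silyl triflate, aprotic, cold) is driven by formation of hexamethyldisiloxane and avoids the protic acid and free diol that could strip the aryl MOM ether.

**Step 5**
Reactants: 8 3-bromo-5-(1,3-dioxolan-2-yl)-2-(methoxymethoxy)phenyl N-isopropylcarbamate; 9 chlorotrimethylsilane
Product: 12 3-bromo-5-(1,3-dioxolan-2-yl)-2-(methoxymethoxy)-6-(trimethylsilyl)phenyl N-isopropylcarbamate, via N-TBS carbamate 10 (not isolated), via C3-silylated N-TBS carbamate 11 (not isolated)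
Conditions: TBSOTf, TMEDA, Et2O, 0 °C → rt; then TMSCl, lithium 2,2,6,6-tetramethylpiperidide (LiTMP, excess), THF, −78 °C; then MeOH, aq NH4Cl
Reagents that add atoms: chlorotrimethylsilane, C[Si](C)(C)Cl
Why: Directed ortho-metalation of the carbamate after in situ N-silylation, run with a lithium amide that, unlike an alkyllithium, does not exchange with the C6 bromide: it removes C3–H, the only proton ortho to the carbamate and also flanked by the acetal, the aryllithium is silylated as it forms by the TMSCl already present (in situ quench, no time for anionic Fries rearrangement), and the N–Si bond is hydrolysed on work-up.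

**Step 6**
Reactants: 12 3-bromo-5-(1,3-dioxolan-2-yl)-2-(methoxymethoxy)-6-(trimethylsilyl)phenyl N-isopropylcarbamate; 13 N-phenylbis(trifluoromethanesulfonimide)
Product: 15 3-bromo-5-(1,3-dioxolan-2-yl)-2-(methoxymethoxy)-6-(trimethylsilyl)phenyl trifluoromethanesulfonate, via silylphenol 14 (not isolated)
Conditions: DBU, Et2NH, MeCN, 40 °C; then PhNTf2, 40 °C
Reagents that add atoms: N-phenylbis(trifluoromethanesulfonimide), O=S(=O)(N(c1ccccc1)S(=O)(=O)C(F)(F)F)C(F)(F)F
Why: E1cB cleavage of the secondary carbamate (N–H deprotonation, loss of phenoxide, isocyanate scavenged by Et2NH) followed by O-triflation of the phenoxide in the same flask, under base mild enough for the aryl–silicon bond, the acetal and the MOM ether.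

**Step 7**
Reactants: 15 3-bromo-5-(1,3-dioxolan-2-yl)-2-(methoxymethoxy)-6-(trimethylsilyl)phenyl trifluoromethanesulfonate; 16 CuBr2; 17 tetrabutylammonium bromide
Product: 19 2-[2,3,5-tribromo-4-(methoxymethoxy)phenyl]-1,3-dioxolane, via aryne 18 (not isolated)
Conditions: CsF, CuBr2 (3 equiv), n-Bu4NBr (6 equiv), MeCN, 4 Å MS, rt
Reagents that add atoms: CuBr2, Br[Cu]Br; tetrabutylammonium bromide, CCCC[N+](CCCC)(CCCC)CCCC.[Br-]
Why: Fluoride from CsF adds to the C3 trimethylsilyl group and the resulting aryl anion expels the C2 triflate (1,2-elimination) to give aryne 18 with no acid or strong base present, so C6–Br, the dioxolane and the MOM ether persist. The bromocuprate formed from CuBr2 and n-Bu4NBr then transfers bromide to C3, the aryne carbon remote from the C1 alkoxy group and the one preferred by nucleophiles in 3-alkoxyarynes, while C2 binds copper; a second divalent copper centre oxidises this aryl–copper species to trivalent copper, and reductive elimination forms C2–Br, leaving monovalent copper as CuBr. The closest known reaction types are the vicinal dichlorination of arynes with Li2CuCl4 and the insertion of fluoride-generated arynes into molecular iodine. No ring is closed and no stereocentre is created. The step needs chemoselectivity for double bromine transfer over capture of the aryne by a proton or by fluoride, which is secured by the dry medium, sparingly soluble CsF and an excess of a lithium-free bromocuprate (lithium ions would tie up fluoride as LiF). Site selectivity does not matter, because both aryne carbons end up with bromine whichever is attacked first.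

**Step 8**
Reactants: 19 2-[2,3,5-tribromo-4-(methoxymethoxy)phenyl]-1,3-dioxolane
Product: 20 2,3,5-tribromo-4-hydroxybenzaldehyde
Conditions: 2 M aq HCl, THF, 50 °C
Reagents that add atoms: water, O
Why: Acid-catalysed acetal hydrolysis cleaves the dioxolane and the MOM ether (itself a formaldehyde acetal) in one operation, and the aryl bromides are inert to aqueous acid.

**Step 9**
Reactants: 20 2,3,5-tribromo-4-hydroxybenzaldehyde
Product: 21 2,3,6-tribromo-4-(hydroxymethyl)phenol
Conditions: NaBH4, THF/H2O, 0 °C; then aq NH4Cl
Reagents that add atoms: none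
Why: Borohydride reduction of the aldehyde to the primary alcohol leaves aryl bromides and the phenol alone, and the near-neutral, methanol-free work-up avoids solvolysis of the para-hydroxybenzyl alcohol.

**Compound list**
1 | 5-bromovanillin (3-bromo-4-hydroxy-5-methoxybenzaldehyde) | COc1cc(C=O)cc(Br)c1O | starting material
2 | 3-bromo-4,5-dihydroxybenzaldehyde | O=Cc1cc(O)c(O)c(Br)c1 | intermediate
3 | chloromethyl methyl ether | COCCl | starting material
4 | 3-bromo-5-hydroxy-4-(methoxymethoxy)benzaldehyde | COCOc1c(O)cc(C=O)cc1Br | intermediate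
5 | isopropyl isocyanate | CC(C)N=C=O | starting material
6 | 3-bromo-5-formyl-2-(methoxymethoxy)phenyl N-isopropylcarbamate | COCOc1c(Br)cc(C=O)cc1OC(=O)NC(C)C | intermediate
7 | 1,2-bis(trimethylsilyloxy)ethane | C[Si](C)(C)OCCO[Si](C)(C)C | starting material
8 | 3-bromo-5-(1,3-dioxolan-2-yl)-2-(methoxymethoxy)phenyl N-isopropylcarbamate | COCOc1c(Br)cc(C2OCCO2)cc1OC(=O)NC(C)C | intermediate
9 | chlorotrimethylsilane | C[Si](C)(C)Cl | starting material
10 | 3-bromo-5-(1,3-dioxolan-2-yl)-2-(methoxymethoxy)phenyl N-(tert-butyldimethylsilyl)-N-isopropylcarbamate | COCOc1c(Br)cc(C2OCCO2)cc1OC(=O)N(C(C)C)[Si](C)(C)C(C)(C)C | intermediate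
11 | 3-bromo-5-(1,3-dioxolan-2-yl)-2-(methoxymethoxy)-6-(trimethylsilyl)phenyl N-(tert-butyldimethylsilyl)-N-isopropylcarbamate | COCOc1c(Br)cc(C2OCCO2)c([Si](C)(C)C)c1OC(=O)N(C(C)C)[Si](C)(C)C(C)(C)C | intermediate
12 | 3-bromo-5-(1,3-dioxolan-2-yl)-2-(methoxymethoxy)-6-(trimethylsilyl)phenyl N-isopropylcarbamate | COCOc1c(Br)cc(C2OCCO2)c([Si](C)(C)C)c1OC(=O)NC(C)C | intermediate
13 | N-phenylbis(trifluoromethanesulfonimide) | O=S(=O)(N(c1ccccc1)S(=O)(=O)C(F)(F)F)C(F)(F)F | starting material
14 | 3-bromo-5-(1,3-dioxolan-2-yl)-2-(methoxymethoxy)-6-(trimethylsilyl)phenol | COCOc1c(Br)cc(C2OCCO2)c([Si](C)(C)C)c1O | intermediate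
15 | 3-bromo-5-(1,3-dioxolan-2-yl)-2-(methoxymethoxy)-6-(trimethylsilyl)phenyl trifluoromethanesulfonate | COCOc1c(Br)cc(C2OCCO2)c([Si](C)(C)C)c1OS(=O)(=O)C(F)(F)F | intermediate
16 | CuBr2 (copper dibromide) | Br[Cu]Br | starting material
17 | tetrabutylammonium bromide | CCCC[N+](CCCC)(CCCC)CCCC.[Br-] | starting material
18 | 5-bromo-3-(1,3-dioxolan-2-yl)-6-(methoxymethoxy)benzyne (aryne across C2–C3) | COCOC1=C(Br)C=C(C2OCCO2)C#C1 | intermediate
19 | 2-[2,3,5-tribromo-4-(methoxymethoxy)phenyl]-1,3-dioxolane | COCOc1c(Br)cc(C2OCCO2)c(Br)c1Br | intermediate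
20 | 2,3,5-tribromo-4-hydroxybenzaldehyde | O=Cc1cc(Br)c(O)c(Br)c1Br | intermediate
21 | 2,3,6-tribromo-4-(hydroxymethyl)phenol | OCc1cc(Br)c(O)c(Br)c1Br | target

**Total step count:** 9. **Longest linear sequence:** 9 steps, from 1.

**Steps most likely to fail**

Step 7. After the first bromide has added, the C2 carbon may pick up a proton instead of a second bromine. Fluoride may also be held back by the copper salt, so that aryne formation stalls. The fallback splits the double bromination into a nucleophilic and an electrophilic half. From 15, CsF with n-Bu4NBr and t-BuOH as proton donor in MeCN (aryne hydrobromination: bromide at C3, proton at C2) should give 2-[2,5-dibromo-4-(methoxymethoxy)phenyl]-1,3-dioxolane F1. Aqueous HCl in THF should then unmask 2,5-dibromo-4-hydroxybenzaldehyde F2. Br2 with NaOAc in AcOH brominates the only free position ortho to the phenol, C2, by electrophilic aromatic substitution, and the route is rejoined at 20.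

Step 5. The amide base may deprotonate C5 beside the bromine (followed by loss of LiBr or silylation at the wrong carbon), or metalation at C3 may be too slow. The fallback places silicon on C3 by halogen–lithium exchange and a retro-Brook shift instead of deprotonation. From 4, iodination with N-iodosuccinimide in MeCN at the position between hydroxyl and formyl group should give 5-bromo-3-hydroxy-2-iodo-4-(methoxymethoxy)benzaldehyde F3. Hexamethyldisilazane converts it into 5-bromo-2-iodo-4-(methoxymethoxy)-3-(trimethylsilyloxy)benzaldehyde F4. Acetalisation with 7 and catalytic TMSOTf gives [5-bromo-3-(1,3-dioxolan-2-yl)-2-iodo-6-(methoxymethoxy)phenoxy]trimethylsilane F5. One equivalent of n-BuLi in THF at −100 °C exchanges iodine faster than bromine, and the aryllithium takes the silyl group from oxygen (1,3 O-to-C shift). The lithium phenoxide of 14 is triflated in the same flask with 13, and the route is rejoined at 15.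

Step 2. Alkylation may occur at the wrong hydroxyl or at both. The fallback differentiates the hydroxyls by leaving-group ability instead of by acidity-controlled alkylation. From 2, excess 5 with catalytic Et3N gives 3-bromo-5-formyl-1,2-phenylene bis(N-isopropylcarbamate) F6. One equivalent of Et2NH with DBU removes, by E1cB elimination, the carbamate on the better-leaving phenoxide (para to the formyl group, ortho to bromine); any O-to-O carbamoyl shift leads to the same isomer, 3-bromo-5-formyl-2-hydroxyphenyl N-isopropylcarbamate F7. MOMCl with i-Pr2NEt caps the freed hydroxyl and the route is rejoined at 6.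

**Further compounds**
F1 | step 7 | 2-[2,5-dibromo-4-(methoxymethoxy)phenyl]-1,3-dioxolane | COCOc1cc(Br)c(C2OCCO2)cc1Br
F2 | step 7 | 2,5-dibromo-4-hydroxybenzaldehyde | O=Cc1cc(Br)c(O)cc1Br
F3 | step 5 | 5-bromo-3-hydroxy-2-iodo-4-(methoxymethoxy)benzaldehyde | COCOc1c(O)c(I)c(C=O)cc1Br
F4 | step 5 | 5-bromo-2-iodo-4-(methoxymethoxy)-3-(trimethylsilyloxy)benzaldehyde | COCOc1c(O[Si](C)(C)C)c(I)c(C=O)cc1Br
F5 | step 5 | [5-bromo-3-(1,3-dioxolan-2-yl)-2-iodo-6-(methoxymethoxy)phenoxy]trimethylsilane | COCOc1c(O[Si](C)(C)C)c(I)c(C2OCCO2)cc1Br
F6 | step 2 | 3-bromo-5-formyl-1,2-phenylene bis(N-isopropylcarbamate) | CC(C)NC(=O)Oc1cc(C=O)cc(Br)c1OC(=O)NC(C)C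
F7 | step 2 | 3-bromo-5-formyl-2-hydroxyphenyl N-isopropylcarbamate | CC(C)NC(=O)Oc1cc(C=O)cc(Br)c1O
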